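The earlier runs and the new flask were computed with made-up constants.

Reckon time here as hours multiplied by the loading of D, not as plain hours, and two of the earlier runs collapse into one.

| flask | G | D | remark | time |
|---|---|---|---|---|
| ochre | 0.10 M (fed, over 6.0 min) | 3 mol% | run made earlier |  |
| violet | 0.10 M (fed, over 6.0 min) | 6.8 mol% | run made earlier |  |
| grey | 0.15 M (fed, over 6.0 min) | 4.5 mol% | run made earlier |  |
| flask | 0.10 M (fed, over 6.0 min) | 4.5 mol% |  | 2.0 h |

| run | time / h | X / % | G / % |
|---|---|---|---|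
| ochre | 0.133 | 0 | 93.7 |
| ochre | 0.333 | 0.5 | 83.6 |
| ochre | 0.667 | 3.5 | 68.6 |
| ochre | 1.00 | 8.3 | 55.6 |
| ochre | 1.33 | 12.4 | 45.4 |
| ochre | 2.00 | 25.1 | 24.1 |
| ochre | 2.50 | 35.0 | 13.6 |
| violet | 0.200 | 0.5 | 80.4 |
| violet | 0.333 | 2.3 | 66.2 |
| violet | 0.417 | 3.8 | 59.4 |
| violet | 0.667 | 7.5 | 38.2 |
| violet | 1.00 | 14.7 | 16.0 |
| violet | 1.50 | 27.3 | 3.1 |
| violet | 2.50 | 50.6 | 0.4 |
| grey | 0.200 | 0.3 | 85.4 |
| grey | 0.667 | 3.3 | 51.4 |
| grey | 1.00 | 11.3 | 30.1 |
| grey | 1.50 | 23.2 | 11.2 |
| grey | 2.50 | 45.7 | 0 |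

(scatter of a reading: 1 percentage point)



- amount of X in the flask at 2.0 h, in percent of the G charged
- amount of G in the flask at 2.0 h, in percent of the G charged
- amount of J in the flask at 2.0 h, in percent of the G charged

Ochre and violet share their charge of G and their feed and differ in D, so set their late readings side by side, with θ the loading times the time:

- ochre, 2.00 h: θ 0.0600 h, G 24.1%
- violet, 1.00 h: θ 0.0680 h, G 16.0%
- ochre, 2.50 h: θ 0.0750 h, G 13.6%
- violet, 1.50 h: θ 0.102 h, G 3.1%

Read down the rows: θ rises and G falls, although the rows alternate between two runs, so at this charge and feed they lie on one curve. Grey doesn't belong on it, since its charge is 0.15 M: at θ 0.0450 h it shows 30.1% of G, less than violet's 38.2% at 0.0454 h.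

The X readings don't follow θ: ochre at 2.00 h has 25.1% of X, more than violet's 14.7% at 1.00 h, where θ is larger. So I use θ for G and not for X.

The flask has the charge and feed of ochre and violet, and at 2.0 h it stands at 0.0900 h: that is its catalyst time θ, the loading of D as a fraction of G times the hours run. This lies between the last two rows. Low on the curve I take the fall as pseudo-first-order, so I interpolate in ln c_G and get 5.98% of G.

The forecast gives X 32%, G 7.3% and J 60.7%, saying “the integrated form gives G ≈ 7% at 2 h”.

The flask gives X 32.6%, G 7.07% and J 59.7%.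

    G.D ⇌ Z (K = 0.330, k = 10.0 min⁻¹)
    G + D → G.D (k = 8.80 M⁻¹ min⁻¹)
    Z → D + J (k = 1.70 min⁻¹)
    J → X (k = 0.00640 min⁻¹)

At θ 0.0900 h the flask holds 1.1 percentage points more G than my interpolation, against a scatter of 1 point in the readings. It is not at rest. Left ten times as long, it ends with G at 0%, J at 0.0688% and X at 99.9%, so hardly any of the J remains and the 59.7% of J now present has become X.

Read at 50 min, the same flask stands at θ 0.0375 h, between ochre's readings at 1.00 h and 1.33 h, and the same interpolation gives 47.7% of G. The computed flask has 46.4%.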